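Slowness opened the meeting: the reciprocal of the dissolution coefficient is 4.35 min, far longer than the 0.375 s relaxation half-life of starting material and intermediate by step 1 in alpha. The flasks and questions were then tabled.

| flask | solid substrate | first nucleophile | second nucleophile | time | remark | temperature |
|---|---|---|---|---|---|---|
| gamma | 10 mM | 5.00 mM | 15.0 mM | 15 min | at 5 °C until 5.0 min, from then on at 35 °C |  |
| beta | 10 mM | 5.00 mM | 15.0 mM | 15 min |  | 20 °C |
| delta | 10 mM | 5.00 mM | 15.0 mM | 15 min |  | 35 °C |
| alpha | 10 mM | 5.00 mM | 15.0 mM | 15 min |  | 5 °C |

    starting material ⇌ intermediate (K1 = 0.0018, k1 = 5.1 /min, Ea1 = 82.0 kJ/mol, ΔH1 = 5.00 kJ/mol)
    first nucleophile + intermediate → target (k2 = 84000 /M/min, Ea2 = 40.0 kJ/mol)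
    second nucleophile + intermediate → other capture product (k3 = 10000 /M/min, Ea3 = 51.0 kJ/mol)
    solid substrate ⇌ starting material, rate k4*(cs4 - [starting material]) while solid is left; crystals form when [starting material] > cs4 (cs4 = 3.6 mM, k4 = 0.23 /min)
    (constants at 35 °C)

- solid substrate is a solid; its amount is given per volume of the solution
- all constants are for 35 °C and move with temperature by the activation energies and enthalpies
- at the start none of the solid substrate is in solution
- what has only dissolved of solid substrate counts as not reacted

- the flask with the highest share of target in all that became target or other capture product ("all alike" if they lie within 1.5 percentage points) (gamma / beta / delta / alpha / all alike)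
- share of target in all that became target or other capture product, gamma
- share of target in all that became target or other capture product, beta
- share of target in all that became target or other capture product, delta
- share of target in all that became target or other capture product, alpha

The chair asked whether that slowness belongs in a reckoning of the share, as distinct from the yield. The kineticist argued that the share can be reached by following one molecule of intermediate. It may revert to starting material, but then it returns to the same fork, so among captures its chance of becoming target is φ = kB·B/(kB·B + kD·D). Here kB and kD are the capture rate constants at the flask's temperature, and B and D are the concentrations of the first and second nucleophile at that moment.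

As minute-taker, I reckoned this fork share by hand. The selectivity factor kB/kD is 8.40 at 35 °C. Capture by the second nucleophile speeds up 8.6-fold from the coldest flask to the hottest, and capture by the first 5.4-fold, so the factor rises to 13.3 at 5 °C. With the charges, φ for alpha is 81.6%, and for delta the share must stay below 73.7%.

The process engineer objected that these hold at the start. In alpha and delta the selectivity factor stands above one , so the first nucleophile falls faster than the second as a fraction of its own charge, and φ falls along each run. The meeting therefore minuted both figures as ceilings, with alpha's the higher. I went no further by hand.

The forecast was then read. It puts alpha on top, with 79% there, 69% in beta, 59% in gamma and 56% in delta, holding that “the cold flask gains both from this higher selectivity and from converting so little that the first nucleophile is barely depleted”. Those point values are its own, since my reckoning gives ceilings and not those numbers.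

The simulation puts alpha on top, as the forecast did, at 78.6%, against 68.7% in beta, 60.2% in gamma and 57.5% in delta. At 15.0 min, alpha retains 65% of its first nucleophile and 97% of its second, so its φ there is 75.0%, and alpha's share lies between the end and starting values. The neighbour of alpha charged with 1.2 mM of first nucleophile starts at φ = 51.6% and ends at 37.5%, and its share comes out between them at 44.8%.

Its constants stand for no real mixture.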